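The ten-membered carbocycle (germacrane numbering: C1=C10 olefin, C3 angelate, C4–C5 epoxide, C6 acetate, C7 isopropyl) is made by contraction of an eleven-membered cyclic ether in which oxygen bridges C6 and C7. That ether, built by Williamson etherification, B-alkyl Suzuki coupling and Nozaki–Hiyama–Kishi closure, already holds both E olefins, the C3 carbinol and C7. The key [1,2]-Wittig shift exploits the C6 position, allylic to C4=C5 and alpha to the ring oxygen: lithiation there moves C7 from oxygen to C6, forms the C6–C7 ring bond, turns the ring oxygen into the C6 hydroxyl and sets C6 from C7. Acylation, hydroxyl-directed epoxidation and acetylation finish.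

Key step: step 12

Remark: the target is read as the (3R,4R,5R,6S,7S) angelate, (2Z)-2-methylbut-2-enoate, with an E C1=C10 olefin and a trans C4–C5 epoxide; germacrane numbering is used for the ring atoms throughout.
Remark: 1, 3, 5 and 20 are taken as commercial, and every stereochemical outcome below is an expectation, not a result.

Step 1
Reactants: 1 (±)-4-methylpent-1-en-3-ol
Product: 2 (R)-4-methylpent-1-en-3-ol
Conditions: Ti(OiPr)4, L-(+)-diisopropyl tartrate, t-BuOOH (0.6 equiv), 4 Å MS, CH2Cl2, −20 °C
Reagents that add atoms: none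
Why: Sharpless kinetic resolution, in which the titanium tartrate catalyst should epoxidise the (S)-alcohol much faster, so that the unreacted (R)-alcohol is recovered enantioenriched and supplies the stereocentre that becomes C7.

Step 2
Reactants: 2 (R)-4-methylpent-1-en-3-ol; 3 1-bromobut-2-yne
Product: 4 (3R)-3-(but-2-yn-1-yloxy)-4-methylpent-1-ene
Conditions: NaH, THF, 0 °C; then 3, Bu4NI (cat.), 0 °C to rt
Reagents that add atoms: none
Why: Williamson ether synthesis, in which the sodium alkoxide displaces the primary propargylic bromide by SN2 without touching the carbinol centre, and which installs the future ring oxygen together with C6, C5, C4 and the C4 methyl.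

Step 3
Reactants: 5 pent-3-yn-1-ol
Product: 6 tert-butyldimethyl(pent-3-yn-1-yloxy)silane
Conditions: TBSCl, imidazole, CH2Cl2, rt
Reagents that add atoms: tert-butyldimethylsilyl chloride, CC(C)(C)[Si](C)(C)Cl
Why: Silylation of the primary alcohol, which removes the free hydroxyl that would otherwise steer zirconium to the wrong alkyne carbon in step 4.

Step 4
Reactants: 6 tert-butyldimethyl(pent-3-yn-1-yloxy)silane
Product: 8 tert-butyl{[(3E)-4-iodopent-3-en-1-yl]oxy}dimethylsilane, via alkenylzirconocene chloride 7 (not isolated)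
Conditions: Cp2Zr(H)Cl, THF, rt to 45 °C; then I2, 0 °C
Reagents that add atoms: iodine, [I][I]
Why: Hydrozirconation–iodination, in which syn addition of Zr–H should place zirconium on the less hindered methyl-bearing alkyne carbon after equilibration and iodinolysis with retention gives the (E)-2-iodoalkene that fixes the C1=C10 geometry.

Step 5
Reactants: 4 (3R)-3-(but-2-yn-1-yloxy)-4-methylpent-1-ene; 8 tert-butyl{[(3E)-4-iodopent-3-en-1-yl]oxy}dimethylsilane
Product: 10 tert-butyl{[(3E,7S)-7-(but-2-yn-1-yloxy)-4,8-dimethylnon-3-en-1-yl]oxy}dimethylsilane, via B-alkyl-9-BBN adduct 9 (not isolated)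
Conditions: 4, 9-BBN-H, THF, 0 °C to rt; then 8, Pd(dppf)Cl2 (cat.), AsPh3, Cs2CO3, DMF/H2O, rt
Reagents that add atoms: none
Why: B-alkyl Suzuki–Miyaura coupling, in which 9-BBN-H should hydroborate the monosubstituted alkene in preference to the internal alkyne and the primary alkylborane couples with the alkenyl iodide with retention of geometry to form the C9–C10 bond.

Step 6
Reactants: 10 tert-butyl{[(3E,7S)-7-(but-2-yn-1-yloxy)-4,8-dimethylnon-3-en-1-yl]oxy}dimethylsilane
Product: 12 tert-butyl{[(3E,7S)-7-{[(2E)-3-iodobut-2-en-1-yl]oxy}-4,8-dimethylnon-3-en-1-yl]oxy}dimethylsilane, via alkenylzirconocene chloride 11 (not isolated)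
Conditions: Cp2Zr(H)Cl, THF, rt to 40 °C; then I2, 0 °C
Reagents that add atoms: iodine, [I][I]
Why: Hydrozirconation–iodination of the methyl alkyne, in which zirconium should add syn to the methyl-bearing carbon away from the branched alkoxymethyl group and iodinolysis gives the (E)-3-iodobut-2-enyl ether that carries the C4=C5 geometry.

Step 7
Reactants: 12 tert-butyl{[(3E,7S)-7-{[(2E)-3-iodobut-2-en-1-yl]oxy}-4,8-dimethylnon-3-en-1-yl]oxy}dimethylsilane
Product: 13 (3E,7S)-7-{[(2E)-3-iodobut-2-en-1-yl]oxy}-4,8-dimethylnon-3-en-1-ol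
Conditions: Bu4NF, THF, 0 °C
Reagents that add atoms: none
Why: Fluoride desilylation of the primary silyl ether, which nothing else in the molecule should feel.

Step 8
Reactants: 13 (3E,7S)-7-{[(2E)-3-iodobut-2-en-1-yl]oxy}-4,8-dimethylnon-3-en-1-ol
Product: 14 (3E,7S)-7-{[(2E)-3-iodobut-2-en-1-yl]oxy}-4,8-dimethylnon-3-enal
Conditions: Dess–Martin periodinane, NaHCO3, CH2Cl2, 0 °C
Reagents that add atoms: none
Why: Buffered Dess–Martin oxidation, which should give the beta,gamma-unsaturated aldehyde without base so that the C1=C10 olefin does not move into conjugation, the aldehyde being used crude.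

Step 9
Reactants: 14 (3E,7S)-7-{[(2E)-3-iodobut-2-en-1-yl]oxy}-4,8-dimethylnon-3-enal
Product: 15 (3E,7E,11S)-4,8-dimethyl-11-(propan-2-yl)oxacycloundeca-3,7-dien-5-ol as both C5 epimers (C5 is germacrane C3)
Conditions: CrCl2 (excess), NiCl2 (cat.), DMSO/THF, rt, 2 mM by slow addition
Reagents that add atoms: none
Why: Nozaki–Hiyama–Kishi macrocyclisation, in which the alkenylchromium species formed with retention of geometry adds to the aldehyde at high dilution and closes the eleven-membered oxacycle at C3–C4, the C3 carbinol being formed without control and converged in steps 10 and 11.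

Step 10
Reactants: 15 (3E,7E,11S)-4,8-dimethyl-11-(propan-2-yl)oxacycloundeca-3,7-dien-5-ol (epimers)
Product: 16 (3E,7E,11S)-4,8-dimethyl-11-(propan-2-yl)oxacycloundeca-3,7-dien-5-one
Conditions: Dess–Martin periodinane, NaHCO3, CH2Cl2, 0 °C
Reagents that add atoms: none
Why: Dess–Martin oxidation of the allylic alcohol, which erases the uncontrolled C3 centre as the enone under non-basic conditions.

Step 11
Reactants: 16 (3E,7E,11S)-4,8-dimethyl-11-(propan-2-yl)oxacycloundeca-3,7-dien-5-one
Product: 17 (3E,5R,7E,11S)-4,8-dimethyl-11-(propan-2-yl)oxacycloundeca-3,7-dien-5-ol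
Conditions: (S)-1-methyl-3,3-diphenyltetrahydro-1H,3H-pyrrolo[1,2-c][1,3,2]oxazaborole (0.2 equiv), catecholborane, toluene, −78 °C
Reagents that add atoms: none
Why: Corey–Bakshi–Shibata reduction, in which the alpha-methyl alkenyl arm acts as the large group so that the (S)-oxazaborolidine should deliver hydride 1,2 to the face that gives the (3R)-allylic alcohol by reagent control.

Step 12
Reactants: 17 (3E,5R,7E,11S)-4,8-dimethyl-11-(propan-2-yl)oxacycloundeca-3,7-dien-5-ol
Product: 19 (1S,2E,4R,6E,10S)-3,7-dimethyl-10-(propan-2-yl)cyclodeca-2,6-diene-1,4-diol [(3R,6S,7S)-germacra-1(10),4-diene-3,6-diol], via C6-lithiated lithium alkoxide 18 (not isolated)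
Conditions: s-BuLi (2.4 equiv), THF, −78 °C to −25 °C; then H2O
Reagents that add atoms: none
Why: [1,2]-Wittig rearrangement, used as a one-atom ring contraction of a cyclic ether. After the first equivalent of base has made the C3 lithium alkoxide, s-BuLi removes a C6 proton, the only C–H that is both allylic to C4=C5 and alpha to the ring oxygen, to give 18; the O–C7 bond then homolyses to a chain-tethered pair of a C6 oxyallyl radical anion and the secondary C7 radical, which recombine at C6, so that no new cyclisation mode is involved: the eleven-membered oxacycle contracts to the ten-membered carbocycle by a 1,2-shift of C7 from oxygen to carbon and the ring oxygen becomes the C6 alkoxide. The closest known reactions are the [1,2]-Wittig shift of allyl sec-alkyl ethers and the anionic ring contraction of alpha-metalated cyclic ethers. C7 should keep its configuration because the tether makes recombination faster than rotation of the radical, and the new C6 centre is set by substrate control from C7, the pair closing through the crown-like germacradiene conformation that places the C6 oxygen and the C7 isopropyl group trans and pseudo-equatorial (6S). The step needs lithiation at C6 and not at C3, and [1,2] recombination and not a [1,4] or [2,3] shift: the free C3 alkoxide shuts down C3–H removal and 1,4-elimination, C4 is fully substituted and a [1,4] shift would demand an eight-membered ring holding the E C1=C10 olefin, and C7 carries no allyl group.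

Step 13
Reactants: 19 (3R,6S,7S)-germacra-1(10),4-diene-3,6-diol; 20 angelic acid [(2Z)-2-methylbut-2-enoic acid]
Product: 21 (3R,6S,7S)-6-hydroxygermacra-1(10)E,4E-dien-3-yl (2Z)-2-methylbut-2-enoate
Conditions: 20, 2,4,6-trichlorobenzoyl chloride, Et3N, toluene, rt; then 19, 45 °C
Reagents that add atoms: none
Why: Yamaguchi-type mixed-anhydride esterification without a nucleophilic catalyst, which should transfer the (Z)-acyl group without isomerisation and to the C3 hydroxyl, because the C6 hydroxyl is shielded by the adjacent isopropyl-bearing C7.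

Step 14
Reactants: 21 (3R,6S,7S)-6-hydroxygermacra-1(10)E,4E-dien-3-yl (2Z)-2-methylbut-2-enoate
Product: 22 (3R,4R,5R,6S,7S)-4,5-epoxy-6-hydroxygermacr-1(10)E-en-3-yl (2Z)-2-methylbut-2-enoate
Conditions: VO(acac)2 (cat.), t-BuOOH, CH2Cl2, 0 °C
Reagents that add atoms: tert-butyl hydroperoxide, CC(C)(C)OO
Why: Hydroxyl-directed VO(acac)2 epoxidation, in which the C6 vanadate ester should deliver oxygen to the C4=C5 olefin on the face that avoids A(1,3) strain between C6 and the cis C4 methyl, giving the threo (4R,5R) epoxide, while the remote C1=C10 olefin and the electron-poor angelate stay untouched.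

Step 15
Reactants: 22 (3R,4R,5R,6S,7S)-4,5-epoxy-6-hydroxygermacr-1(10)E-en-3-yl (2Z)-2-methylbut-2-enoate
Product: 23 (3R,4R,5R,6S,7S)-6-acetoxy-4,5-epoxygermacr-1(10)E-en-3-yl (2Z)-2-methylbut-2-enoate (CNP0180504.3)
Conditions: Ac2O, pyridine, 4-(dimethylamino)pyridine (cat.), CH2Cl2, rt
Reagents that add atoms: acetic anhydride, CC(=O)OC(C)=O
Why: Base-catalysed acetylation of the remaining hindered secondary alcohol, under conditions mild enough to leave the epoxide and the angelate intact.

Compound list
1 | (±)-4-methylpent-1-en-3-ol | CC(C)C(O)C=C | starting material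
2 | (R)-4-methylpent-1-en-3-ol | C=C[C@H](O)C(C)C | intermediate
3 | 1-bromobut-2-yne | CC#CCBr | starting material
4 | (3R)-3-(but-2-yn-1-yloxy)-4-methylpent-1-ene | C=C[C@H](OCC#CC)C(C)C | intermediate
5 | pent-3-yn-1-ol | CC#CCCO | starting material
6 | tert-butyldimethyl(pent-3-yn-1-yloxy)silane | CC#CCCO[Si](C)(C)C(C)(C)C | intermediate
7 | chlorobis(cyclopentadienyl)[(2E)-5-(tert-butyldimethylsilyloxy)pent-2-en-2-yl]zirconium (not isolated) | C/C(=C\CCO[Si](C)(C)C(C)(C)C)[Zr](Cl)(C1C=CC=C1)C1C=CC=C1 | intermediate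
8 | tert-butyl{[(3E)-4-iodopent-3-en-1-yl]oxy}dimethylsilane | I/C(C)=C/CCO[Si](C)(C)C(C)(C)C | intermediate
9 | 9-[(3S)-3-(but-2-yn-1-yloxy)-4-methylpentyl]-9-borabicyclo[3.3.1]nonane (not isolated) | CC#CCO[C@@H](CCB1C2CCCC1CCC2)C(C)C | intermediate
10 | tert-butyl{[(3E,7S)-7-(but-2-yn-1-yloxy)-4,8-dimethylnon-3-en-1-yl]oxy}dimethylsilane | C/C(CC[C@H](OCC#CC)C(C)C)=C\CCO[Si](C)(C)C(C)(C)C | intermediate
11 | alkenylzirconocene chloride of 10, zirconium on the methyl-bearing carbon of the former alkyne, E (not isolated) | C/C(CC[C@H](OC/C=C(/[Zr](Cl)(C1C=CC=C1)C1C=CC=C1)C)C(C)C)=C\CCO[Si](C)(C)C(C)(C)C | intermediate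
12 | tert-butyl{[(3E,7S)-7-{[(2E)-3-iodobut-2-en-1-yl]oxy}-4,8-dimethylnon-3-en-1-yl]oxy}dimethylsilane | C/C(CC[C@H](OC/C=C(/I)C)C(C)C)=C\CCO[Si](C)(C)C(C)(C)C | intermediate
13 | (3E,7S)-7-{[(2E)-3-iodobut-2-en-1-yl]oxy}-4,8-dimethylnon-3-en-1-ol | C/C(CC[C@H](OC/C=C(/I)C)C(C)C)=C\CCO | intermediate
14 | (3E,7S)-7-{[(2E)-3-iodobut-2-en-1-yl]oxy}-4,8-dimethylnon-3-enal | C/C(CC[C@H](OC/C=C(/I)C)C(C)C)=C\CC=O | intermediate
15 | (3E,7E,11S)-4,8-dimethyl-11-(propan-2-yl)oxacycloundeca-3,7-dien-5-ol, both C5 epimers | CC(C)[C@@H]1CC/C(C)=C/CC(O)/C(C)=C/CO1 | intermediate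
16 | (3E,7E,11S)-4,8-dimethyl-11-(propan-2-yl)oxacycloundeca-3,7-dien-5-one | CC(C)[C@@H]1CC/C(C)=C/CC(=O)/C(C)=C/CO1 | intermediate
17 | (3E,5R,7E,11S)-4,8-dimethyl-11-(propan-2-yl)oxacycloundeca-3,7-dien-5-ol | CC(C)[C@@H]1CC/C(C)=C/C[C@@H](O)/C(C)=C/CO1 | intermediate
18 | C6-lithiated lithium alkoxide of 17 (not isolated) | CC(C)[C@@H]1CC/C(C)=C/C[C@@H](O[Li])/C(C)=C/C([Li])O1 | intermediate
19 | (1S,2E,4R,6E,10S)-3,7-dimethyl-10-(propan-2-yl)cyclodeca-2,6-diene-1,4-diol | CC(C)[C@@H]1CC/C(C)=C/C[C@@H](O)/C(C)=C/[C@H]1O | intermediate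
20 | angelic acid, (2Z)-2-methylbut-2-enoic acid | C/C=C(/C)C(O)=O | starting material
21 | (3R,6S,7S)-6-hydroxygermacra-1(10)E,4E-dien-3-yl (2Z)-2-methylbut-2-enoate | CC(C)[C@@H]1CC/C(C)=C/C[C@@H](OC(=O)/C(C)=C\C)/C(C)=C/[C@H]1O | intermediate
22 | (3R,4R,5R,6S,7S)-4,5-epoxy-6-hydroxygermacr-1(10)E-en-3-yl (2Z)-2-methylbut-2-enoate | C/C=C(/C)C(=O)O[C@@H]1C/C=C(\C)CC[C@@H](C(C)C)[C@H](O)[C@H]2O[C@@]21C | intermediate
23 | (3R,4R,5R,6S,7S)-6-acetoxy-4,5-epoxygermacr-1(10)E-en-3-yl (2Z)-2-methylbut-2-enoate | C/C=C(/C)C(=O)O[C@@H]1C/C=C(\C)CC[C@@H](C(C)C)[C@H](OC(C)=O)[C@H]2O[C@@]21C | target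

Total step count: 15
Longest linear sequence: 13 steps (steps 1, 2 and 5 to 15; the branch through steps 3 and 4 is equally long)

Steps most likely to fail

Step 12. The tethered radical pair may recombine without facial control at C6; retention at C7 is still expected. The fallback sets out from 19 when it is formed together with the C6 epimer of the diol F1 and comes back at 21. The mixture is esterified at C3 as in step 13, which gives 21 together with the C6 epimer of the angelate F2. Dess–Martin oxidation of the free C6 carbinol then converges both to the enone F3. Reduction of F3 with catecholborane and the (R)-enantiomer of the oxazaborolidine of step 11, the alkenyl arm acting as the large group, should set (6S) by reagent control and return 21.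

Step 9. Intermolecular coupling may outrun closure of the eleven-membered ring, or insertion into the trisubstituted alkenyl iodide may be too slow. The fallback sets out from 10 and comes back at 15, so that steps 6 to 8 are not needed. Desilylation with Bu4NF gives the alkynol F4 and Dess–Martin oxidation gives the ynal F5. Nickel-catalysed reductive alkyne–aldehyde macrocyclisation (Ni(cod)2, PBu3, Et3B, toluene, high dilution) then joins the aldehyde carbon to the methyl-bearing alkyne carbon with syn delivery of hydrogen.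

Step 13. The (Z)-2-methylbut-2-enoyl group may isomerise to the (E)-isomer during acyl transfer. The fallback sets out from 19 and comes back at 21. The C3 hydroxyl is esterified with 2-[bis(2,2,2-trifluoroethoxy)phosphoryl]propanoic acid (EDC, 4-(dimethylamino)pyridine, CH2Cl2) to give the phosphonate ester F6. Still–Gennari olefination of F6 with acetaldehyde (KN(SiMe3)2, 18-crown-6, THF, −78 °C) then builds the (Z)-trisubstituted enoate on the substrate.

Further compounds
F1 | step 12 | C6 epimer of diol 19, (3R,6R,7S)-germacra-1(10),4-diene-3,6-diol | CC(C)[C@@H]1CC/C(C)=C/C[C@@H](O)/C(C)=C/[C@@H]1O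
F2 | step 12 | C6 epimer of angelate 21 | CC(C)[C@@H]1CC/C(C)=C/C[C@@H](OC(=O)/C(C)=C\C)/C(C)=C/[C@@H]1O
F3 | step 12 | (3R,7S)-6-oxogermacra-1(10)E,4E-dien-3-yl (2Z)-2-methylbut-2-enoate | CC(C)[C@@H]1CC/C(C)=C/C[C@@H](OC(=O)/C(C)=C\C)/C(C)=C/C1=O
F4 | step 9 | (3E,7S)-7-(but-2-yn-1-yloxy)-4,8-dimethylnon-3-en-1-ol | C/C(CC[C@H](OCC#CC)C(C)C)=C\CCO
F5 | step 9 | (3E,7S)-7-(but-2-yn-1-yloxy)-4,8-dimethylnon-3-enal | C/C(CC[C@H](OCC#CC)C(C)C)=C\CC=O
F6 | step 13 | (3R,6S,7S)-6-hydroxygermacra-1(10)E,4E-dien-3-yl 2-[bis(2,2,2-trifluoroethoxy)phosphoryl]propanoate | CC(C)[C@@H]1CC/C(C)=C/C[C@@H](OC(=O)C(C)P(=O)(OCC(F)(F)F)OCC(F)(F)F)/C(C)=C/[C@H]1O
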